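**Count the loss.** Count the second end groups first, in fractions of their charge.

| flask | first end groups | second end groups | remark | time |
|---|---|---|---|---|
| summer | 0.10 M | 0.090 M | run made earlier |  |
| winter | 0.10 M | 0.060 M | run made earlier |  |
| dusk | 0.10 M | 0.14 M | run made earlier |  |
| ash | 0.10 M | 0.0900 M | everything together at the start | 2.5 h |
| birch | 0.10 M | 0.0900 M (fed, over 1.5 h) | all else is in the flask from the start; the feed brings no volume worth counting | 2.5 h |
| alder | 0.10 M (fed, over 1.5 h) | 0.0900 M | all else is in the flask from the start; the feed brings no volume worth counting | 2.5 h |
| oak | 0.10 M | 0.0900 M (in portions, 2, over 1.5 h) | first portion at the start, last at 1.5 h | 2.5 h |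

summer run (percent of the first end groups charged)

| time / h | rings / % | links / % | first end groups / % |
|---|---|---|---|
| 0.333 | 66.1 | 6.8 | 24.5 |
| 0.833 | 70.0 | 3.0 | 24.2 |
| 1.50 | 73.6 | 0.2 | 26.2 |
| 2.50 | 75.3 | 0 | 27.5 |

winter run (percent of the first end groups charged)

| time / min | rings / % | links / % | first end groups / % |
|---|---|---|---|
| 30.0 | 51.9 | 3.2 | 46.5 |
| 60.0 | 54.3 | 0.5 | 46.1 |
| 90.0 | 52.6 | 1.2 | 45.4 |
| 120 | 54.4 | 0.5 | 46.8 |

dusk run (percent of the first end groups charged)

| time / min | rings / % | links / % | first end groups / % |
|---|---|---|---|
| 10.0 | 80.3 | 15.4 | 7.4 |
| 20.0 | 83.4 | 8.4 | 7.9 |
| 50.0 | 88.7 | 3.4 | 9.1 |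
| 120 | 92.1 | 0 | 7.3 |

(scatter of a reading: 1 percentage point)

- steps that have been proposed: first end groups + second end groups <-> links; first end groups + second end groups -> rings; 2 second end groups -> homo dimer

1. which flask leads in amount of rings, in percent of the first end groups charged ("all alike" within 1.5 percentage points) (ash / birch / alder / oak / all alike)
2. how much rings is there at the end, in percent of the first end groups charged: ash
3. how much rings is there at the end, in percent of the first end groups charged: birch
4. how much rings is there at the end, in percent of the first end groups charged: alder
5. how much rings is there at the end, in percent of the first end groups charged: oak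

One ring takes one of each end group, and second end groups are the limiting reagent in ash, charged at 0.0900 M against 0.10 M of first end groups, so the ring ceiling there is 90.0 % of the first end groups charged. I compute the correction. Summer ends at 75.3 % rings, which gives 16.3 %: the loss share, the fraction of the second end groups charged that is not in rings at the end. The same reading gives 9.33 % for winter and 34.2 % for dusk, each with the scatter of 1 percentage point in its rings.

**A doubt.** Perhaps the summer loss is unfinished reaction rather than homo dimer. But first end groups in summer read 24.5 % at 0.333 h and 27.5 % at 2.50 h, so they stop falling early, and I book the loss as homo dimer.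

**My estimate.** Ash repeats summer, so I expect 75.3 % rings. Birch spreads its second end groups over 1.5 h, and the loss share reads lower with less second per first, 9.33 % in winter against 34.2 % in dusk, so I put birch near the ceiling. Oak's first portion has a ratio of second to first of 0.450, below winter's 0.600, and at winter's loss share it gives 40.8 %. The objection is that the second portion meets fewer first end groups, but its ratio of 0.760 is still lower than summer's. I take summer's share for that portion, which gives oak a total of 78.5 %. Alder starts with no first end groups in the flask, which lies beyond the readings, so I claim a loss above dusk's, meaning rings below 59.2 %.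

**The forecast.** It names birch, with ash 75 %, birch 87 %, oak 80 % and alder 28 %. Its oak stands above mine, and of alder it says: “The rate constant is only a lower bound”.

**The flask.** The leader is birch: ash 73.2 %, birch 90.0 %, oak 82.2 %, alder 22.6 %.

    first end groups + second end groups ⇌ links (K = 46.0 M⁻¹, k = 0.0260 M⁻¹ s⁻¹)
    first end groups + second end groups → rings, rate k2*[first end groups] as long as [second end groups] is above zero (k = 0.00550 s⁻¹)
    2 second end groups → homo dimer (k = 0.0270 M⁻¹ s⁻¹)

**The neighbour.** Alder's loss share is 74.9 %, higher than summer's 16.3 %. The neighbour flask is alder with 0.036 M of second end groups, so its ceiling is 36.0 %. Alder's loss share would leave 9.04 % rings there, but this neighbour gives 18.2 %. Its loss share is therefore 49.5 %, lower than alder's. Two second end groups go into each homo dimer, so that loss, less the links at 0.00745 % of the first end groups charged, makes 0.00891 M of it, and the neighbour holds 0.00890 M after 2.50 h.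

The readings are simulated with made-up constants, and the scatter is random.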